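## Retrosynthetic overview

1. The target is a (2R,3S)-trans flavanone (naringenin unit) whose C3 is bonded to C8'' of an apigenin unit carrying a hydrogen sulfate on O7''. The last operations are re-oxidation of C4, sulfation of the only free hydroxyl (7''-OH) and hydrogenolysis of all benzyl ethers.
2. The strategy rests on flavone ring A (C4a'', C5'', C6'', C7'', C8'', C8a''). It is a phloroglucinol ring whose three oxygens need three fates (ring oxygen O1'', free 5''-OH, 7''-sulfate) and whose C8'' is bonded to the stereocentre C3. The ring is built on C3 from a silyl ynol ether and a 3-alkoxycyclobutenone (bonds C8''–C8a'', C6''–C7'', C4a''–C8a''), so its oxygens are born as OH, OSi(i-Pr)3 and OBn.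
3. Flavone ring C is then closed from the free phenol: ortho-formylation at C4a'', aryl acetylide addition, oxidation to the ynone, 6-endo-dig closure of O1''–C2''.
4. The alkynyl flavan comes from a trans flavanone-3-carboxylate whose pyranone ring is closed by a thiourea-catalysed asymmetric oxa-Michael addition (C2 set there, C3 by equilibration). C4 is kept as a silyl ether until the last basic step is over.
5. Ring order: flavanone ring A (bought) → flavanone pyranone ring → flavone ring A → flavone ring C. Both B rings are bought.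

Key step: step 12

Remarks on the chemistry (assumptions):
- The quinine-derived thiourea is taken to give the (2R) ring closure. Should the sense be opposite, its quinidine-derived pseudo-enantiomer is used and nothing else changes.
- The hindered C3–C8'' axis is treated as a pair of equilibrating rotamers, since the target is defined only at C2 and C3.
- Sulfate monoesters are handled as sodium salts and drawn in the neutral acid form.
- The cyclobutenone carries benzyloxy instead of ethoxy. An ethyl ether at C5'' would need a boron or magnesium halide for its removal, which the benzyl ethers would not reliably survive.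

## Route

Step 1
Reactants: 1 2,4,6-trihydroxyacetophenone; 2 benzyl bromide
Product: 3 1-[2,4-bis(benzyloxy)-6-hydroxyphenyl]ethan-1-one
Conditions: BnBr (2.1 equiv), K2CO3, DMF, 25 °C
Reagents that add atoms: benzyl bromide 2, BrCc1ccccc1
Why: Williamson etherification that should stop at the dibenzyl ether, because the remaining ortho-hydroxyl is hydrogen-bonded to the acetyl carbonyl and is the least nucleophilic oxygen.

Step 2
Reactants: 3 1-[2,4-bis(benzyloxy)-6-hydroxyphenyl]ethan-1-one; 4 di-tert-butyl dicarbonate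
Product: 5 tert-butyl 3-[2,4-bis(benzyloxy)-6-hydroxyphenyl]-3-oxopropanoate
Conditions: LiN(SiMe3)2 (3.3 equiv), THF, −78 °C; Boc2O, −78 → −20 °C; 1 M HCl quench
Reagents that add atoms: di-tert-butyl dicarbonate 4, CC(C)(C)OC(=O)OC(=O)OC(C)(C)C
Why: Crossed Claisen C-acylation of the phenoxide–enolate dianion (the third equivalent of base takes up the β-keto ester proton), with a tert-butyl ester chosen because it does not lactonise to the 4-hydroxycoumarin.

Step 3
Reactants: 5 tert-butyl 3-[2,4-bis(benzyloxy)-6-hydroxyphenyl]-3-oxopropanoate; 6 4-(benzyloxy)benzaldehyde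
Product: 7 tert-butyl 2-[2,4-bis(benzyloxy)-6-hydroxybenzoyl]-3-[4-(benzyloxy)phenyl]prop-2-enoate (E/Z mixture)
Conditions: piperidine (10 mol %), AcOH (10 mol %), 4 Å molecular sieves, toluene, 25 °C
Reagents that add atoms: 4-(benzyloxy)benzaldehyde 6, O=Cc1ccc(OCc2ccccc2)cc1
Why: Knoevenagel condensation of the β-keto ester with the aromatic aldehyde at room temperature, where uncatalysed ring closure of the alkylidene should remain slow.

Step 4
Reactants: 7 tert-butyl 2-[2,4-bis(benzyloxy)-6-hydroxybenzoyl]-3-[4-(benzyloxy)phenyl]prop-2-enoate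
Product: 8 tert-butyl (2R,3S)-5,7-bis(benzyloxy)-2-[4-(benzyloxy)phenyl]-4-oxochromane-3-carboxylate (2,3-trans)
Conditions: quinine-derived 3,5-bis(trifluoromethyl)phenyl thiourea (10 mol %), toluene, −25 °C; taken on without delay
Reagents that add atoms: none
Why: Bifunctional thiourea-catalysed intramolecular oxa-Michael addition (6-endo-trig) in which the thiourea binds the β-keto ester and the quinuclidine delivers the phenol to one face of the alkylidene, setting C2 as R, while C3 settles as the trans epimer by equilibration of the β-keto ester.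

Step 5
Reactants: 8 tert-butyl (2R,3S)-5,7-bis(benzyloxy)-2-[4-(benzyloxy)phenyl]-4-oxochromane-3-carboxylate
Product: 9 tert-butyl (2R,4R)-2,3-trans-3,4-trans-5,7-bis(benzyloxy)-2-[4-(benzyloxy)phenyl]-4-hydroxychromane-3-carboxylate
Conditions: NaBH4, CeCl3·7H2O, MeOH/THF, −40 → 0 °C
Reagents that add atoms: none
Why: Luche reduction of the ketone in a non-basic medium that should suppress retro-oxa-Michael opening; axial hydride delivery should give the equatorial (all-trans) alcohol, a placeholder centre that returns to a ketone in step 18.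

Step 6
Reactants: 9 tert-butyl (2R,4R)-2,3-trans-3,4-trans-5,7-bis(benzyloxy)-2-[4-(benzyloxy)phenyl]-4-hydroxychromane-3-carboxylate; 10 tert-butyldimethylsilyl trifluoromethanesulfonate
Product: 11 tert-butyl (2R,4R)-2,3-trans-3,4-trans-5,7-bis(benzyloxy)-2-[4-(benzyloxy)phenyl]-4-(tert-butyldimethylsilyloxy)chromane-3-carboxylate
Conditions: TBSOTf, 2,6-lutidine, CH2Cl2, −78 → −20 °C
Reagents that add atoms: tert-butyldimethylsilyl trifluoromethanesulfonate 10, CC(C)(C)[Si](C)(C)OS(=O)(=O)C(F)(F)F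
Why: Silylation of a hindered secondary alcohol with a silyl triflate under lutidine buffering, which locks C4 as a non-enolisable silyl ether so that C2 and C3 cannot scramble in the basic steps that follow.

Step 7
Reactants: 11 tert-butyl (2R,4R)-2,3-trans-3,4-trans-5,7-bis(benzyloxy)-2-[4-(benzyloxy)phenyl]-4-(tert-butyldimethylsilyloxy)chromane-3-carboxylate
Product: 12 [(2R,4R)-2,3-trans-3,4-trans-5,7,4'-tris(benzyloxy)-4-(tert-butyldimethylsilyloxy)flavan-3-yl]methanol
Conditions: i-Bu2AlH (3 equiv), CH2Cl2, −78 → 0 °C; aq. potassium sodium tartrate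
Reagents that add atoms: none
Why: Hydride reduction of the ester to the primary alcohol with a non-basic aluminium hydride, which should avoid silyl migration from O4 to the new alkoxide.

Step 8
Reactants: 12 [(2R,4R)-2,3-trans-3,4-trans-5,7,4'-tris(benzyloxy)-4-(tert-butyldimethylsilyloxy)flavan-3-yl]methanol
Product: 13 (2R,4R)-2,3-trans-3,4-trans-5,7,4'-tris(benzyloxy)-4-(tert-butyldimethylsilyloxy)flavan-3-carbaldehyde
Conditions: Dess–Martin periodinane, NaHCO3, CH2Cl2, 0 → 25 °C
Reagents that add atoms: none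
Why: Dess–Martin oxidation under buffered neutral conditions, which should leave the C3 centre (substituent equatorial, thermodynamic) and the acid-labile benzylic silyl ether untouched.

Step 9
Reactants: 13 (2R,4R)-2,3-trans-3,4-trans-5,7,4'-tris(benzyloxy)-4-(tert-butyldimethylsilyloxy)flavan-3-carbaldehyde; 14 dimethyl (1-diazo-2-oxopropyl)phosphonate
Product: 15 (2R,4R)-2,3-trans-3,4-trans-5,7,4'-tris(benzyloxy)-4-(tert-butyldimethylsilyloxy)-3-ethynylflavan
Conditions: 14, K2CO3, MeOH/THF, 0 → 25 °C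
Reagents that add atoms: dimethyl (1-diazo-2-oxopropyl)phosphonate 14, COP(=O)(OC)C(=[N+]=[N-])C(C)=O
Why: Ohira–Bestmann (Seyferth–Gilbert) homologation of the aldehyde to the terminal alkyne, in which any C3 epimerisation returns to the all-equatorial isomer and the fixed C4 centre would expose any scrambling at C2 as a separable diastereomer.

Step 10
Reactants: 15 (2R,4R)-2,3-trans-3,4-trans-5,7,4'-tris(benzyloxy)-4-(tert-butyldimethylsilyloxy)-3-ethynylflavan; 16 tert-butyl hydroperoxide; 17 triisopropylsilyl trifluoromethanesulfonate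
Product: 20 (2R,4R)-2,3-trans-3,4-trans-5,7,4'-tris(benzyloxy)-4-(tert-butyldimethylsilyloxy)-3-[(triisopropylsilyloxy)ethynyl]flavan, via lithium acetylide 18 (not isolated), via lithium ynolate 19 (not isolated)
Conditions: n-BuLi, THF, −78 °C; t-BuOOLi (from anhydrous t-BuOOH and LiN(SiMe3)2), −78 → 0 °C; TIPSOTf, −78 °C; pH 7 buffer; Et3N-deactivated silica
Reagents that add atoms: tert-butyl hydroperoxide 16, CC(C)(C)OO; triisopropylsilyl trifluoromethanesulfonate 17, CC(C)[Si](OS(=O)(=O)C(F)(F)F)(C(C)C)C(C)C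
Why: Oxidation of the lithium acetylide by lithium tert-butyl peroxide to the lithium ynolate and O-silylation by the hard silyl triflate, a known route from terminal alkynes to triisopropylsilyl ynol ethers, the silyl group chosen for thermal and chromatographic stability.

Step 11
Reactants: 21 3-ethoxycyclobut-2-en-1-one; 22 benzyl alcohol
Product: 23 3-(benzyloxy)cyclobut-2-en-1-one
Conditions: BnOH (5 equiv), TsOH (2 mol %), 25 °C, reduced pressure (EtOH removed); Et3N quench
Reagents that add atoms: benzyl alcohol 22, OCc1ccccc1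
Why: Acid-catalysed alkoxy exchange of a vinylogous ester (addition–elimination at C3 through the mixed ketal), driven by removal of ethanol and run at room temperature because the ring opens to the ketene near 80 °C.

Step 12
Reactants: 20 (2R,4R)-2,3-trans-3,4-trans-5,7,4'-tris(benzyloxy)-4-(tert-butyldimethylsilyloxy)-3-[(triisopropylsilyloxy)ethynyl]flavan; 23 3-(benzyloxy)cyclobut-2-en-1-one
Product: 28 (2R,4R)-2,3-trans-3,4-trans-5,7,4'-tris(benzyloxy)-4-(tert-butyldimethylsilyloxy)-3-[4-(benzyloxy)-2-hydroxy-6-(triisopropylsilyloxy)phenyl]flavan, via vinylketene 24 (not isolated), via vinylcyclobutenone 25 (not isolated), via dienylketene 26 (not isolated), via cyclohexadienone 27 (not isolated)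
Conditions: 23 (2 equiv, slow addition), toluene, 80 °C, then 110 °C
Reagents that add atoms: 3-(benzyloxy)cyclobut-2-en-1-one 23, O=C1C=C(OCc2ccccc2)C1
Why: At about 80 °C 23 opens by four-electron electrocyclic ring opening to (1-benzyloxyvinyl)ketene 24, which adds across the ynol ether of 20 in a [2+2] cycloaddition to give 4-vinylcyclobutenone 25; 25 opens in the same way to dienylketene 26, which closes to cyclohexadienone 27 and tautomerises to phenol 28. This is the Danheiser benzannulation of a cyclobutenone with a siloxyalkyne, known to give resorcinol monosilyl ethers. The one ring that stays in the product, flavone ring A, is closed by the thermal six-electron (disrotatory) electrocyclisation of 26, which makes C4a''–C8a'' after the cycloaddition has made C8''–C8a'' and C6''–C7''. No stereocentre is created in 28 (the sp3 carbons of 25 and 27 are lost on aromatisation), and C2, C3 and C4 are spectators because the medium is neutral and C4 carries no carbonyl. The step needs one regiochemistry in the [2+2] event, and the polarisation of the ynol ether secures it: its nucleophilic carbon (the one bonded to C3) attacks the ketene carbonyl, so OH and OSi(i-Pr)3 flank C8'' and OBn lies para to it. Slow addition of an excess of 23 keeps the ketene concentration low so that the hindered alkyne can compete with ketene dimerisation.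

Step 13
Reactants: 28 (2R,4R)-2,3-trans-3,4-trans-5,7,4'-tris(benzyloxy)-4-(tert-butyldimethylsilyloxy)-3-[4-(benzyloxy)-2-hydroxy-6-(triisopropylsilyloxy)phenyl]flavan; 29 paraformaldehyde
Product: 30 (2R,4R)-2,3-trans-3,4-trans-5,7,4'-tris(benzyloxy)-4-(tert-butyldimethylsilyloxy)-3-[4-(benzyloxy)-3-formyl-2-hydroxy-6-(triisopropylsilyloxy)phenyl]flavan
Conditions: MgCl2, Et3N, (CH2O)n, THF, 65 °C; aq. NH4Cl
Reagents that add atoms: paraformaldehyde 29, C=O
Why: Magnesium phenoxide-directed ortho-formylation (Casnati–Skattebøl), which delivers formaldehyde only to the one free position ortho to the phenol (C4a'') and leaves the para position C6'' alone.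

Step 14
Reactants: 30 (2R,4R)-2,3-trans-3,4-trans-5,7,4'-tris(benzyloxy)-4-(tert-butyldimethylsilyloxy)-3-[4-(benzyloxy)-3-formyl-2-hydroxy-6-(triisopropylsilyloxy)phenyl]flavan; 31 1-(benzyloxy)-4-ethynylbenzene
Product: 32 (2R,4R)-2,3-trans-3,4-trans-5,7,4'-tris(benzyloxy)-4-(tert-butyldimethylsilyloxy)-3-[4-(benzyloxy)-3-{3-[4-(benzyloxy)phenyl]-1-hydroxyprop-2-yn-1-yl}-2-hydroxy-6-(triisopropylsilyloxy)phenyl]flavan (carbinol epimers; used crude)
Conditions: 31 (3 equiv), n-BuLi (2.9 equiv), THF, −78 °C; then 30, −78 → 0 °C; H2O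
Reagents that add atoms: 1-(benzyloxy)-4-ethynylbenzene 31, C#Cc1ccc(OCc2ccccc2)cc1
Why: 1,2-Addition of a lithium acetylide to the aldehyde, with excess reagent to cover the phenol proton; the new carbinol centre is oxidised away in the next step.

Step 15
Reactants: 32 (2R,4R)-2,3-trans-3,4-trans-5,7,4'-tris(benzyloxy)-4-(tert-butyldimethylsilyloxy)-3-[4-(benzyloxy)-3-{3-[4-(benzyloxy)phenyl]-1-hydroxyprop-2-yn-1-yl}-2-hydroxy-6-(triisopropylsilyloxy)phenyl]flavan
Product: 33 (2R,4R)-2,3-trans-3,4-trans-5,7,4'-tris(benzyloxy)-4-(tert-butyldimethylsilyloxy)-3-[4-(benzyloxy)-3-{3-[4-(benzyloxy)phenyl]prop-2-ynoyl}-2-hydroxy-6-(triisopropylsilyloxy)phenyl]flavan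
Conditions: MnO2 (excess), CH2Cl2, 25 °C
Reagents that add atoms: none
Why: MnO2 oxidation of a benzylic and propargylic carbinol to the ynone, a mild heterogeneous oxidant that should leave the free phenol and both silyl ethers alone.

Step 16
Reactants: 33 (2R,4R)-2,3-trans-3,4-trans-5,7,4'-tris(benzyloxy)-4-(tert-butyldimethylsilyloxy)-3-[4-(benzyloxy)-3-{3-[4-(benzyloxy)phenyl]prop-2-ynoyl}-2-hydroxy-6-(triisopropylsilyloxy)phenyl]flavan
Product: 34 8-[(2R,4R)-2,3-trans-3,4-trans-5,7,4'-tris(benzyloxy)-4-(tert-butyldimethylsilyloxy)flavan-3-yl]-5-(benzyloxy)-2-[4-(benzyloxy)phenyl]-7-(triisopropylsilyloxy)-4H-chromen-4-one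
Conditions: K2CO3, acetone, 56 °C
Reagents that add atoms: none
Why: Base-mediated 6-endo-dig oxa-Michael cyclisation of an ortho-hydroxyaryl ynone, which in an aprotic medium should give the flavone and not the 5-exo aurone, while the aprotic carbonate spares the aryl silyl ether.

Step 17
Reactants: 34 8-[(2R,4R)-2,3-trans-3,4-trans-5,7,4'-tris(benzyloxy)-4-(tert-butyldimethylsilyloxy)flavan-3-yl]-5-(benzyloxy)-2-[4-(benzyloxy)phenyl]-7-(triisopropylsilyloxy)-4H-chromen-4-one
Product: 35 8-[(2R,4R)-2,3-trans-3,4-trans-5,7,4'-tris(benzyloxy)-4-hydroxyflavan-3-yl]-5-(benzyloxy)-2-[4-(benzyloxy)phenyl]-7-hydroxy-4H-chromen-4-one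
Conditions: Bu4NF, AcOH, THF, 0 → 40 °C
Reagents that add atoms: none
Why: Fluoride desilylation of the aryl and the secondary alkyl silyl ether in one operation, buffered with acetic acid and free of the protic acid that would ionise the electron-rich benzylic C4–O bond.

Step 18
Reactants: 35 8-[(2R,4R)-2,3-trans-3,4-trans-5,7,4'-tris(benzyloxy)-4-hydroxyflavan-3-yl]-5-(benzyloxy)-2-[4-(benzyloxy)phenyl]-7-hydroxy-4H-chromen-4-one
Product: 36 (2R,3S)-5,7,4'-tris(benzyloxy)-3-{5-(benzyloxy)-2-[4-(benzyloxy)phenyl]-7-hydroxy-4-oxo-4H-chromen-8-yl}flavan-4-one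
Conditions: MnO2 (excess), CH2Cl2, 25–40 °C
Reagents that add atoms: none
Why: MnO2 oxidation of the benzylic carbinol on the trioxygenated ring to the flavanone ketone, which should leave the acidic 7''-phenol alone and restores the carbonyl only after every basic step, so that the trans C3 centre is never exposed to base.

Step 19
Reactants: 36 (2R,3S)-5,7,4'-tris(benzyloxy)-3-{5-(benzyloxy)-2-[4-(benzyloxy)phenyl]-7-hydroxy-4-oxo-4H-chromen-8-yl}flavan-4-one; 37 sulfur trioxide–pyridine complex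
Product: 38 5-(benzyloxy)-2-[4-(benzyloxy)phenyl]-8-[(2R,3S)-5,7,4'-tris(benzyloxy)-4-oxoflavan-3-yl]-4-oxo-4H-chromen-7-yl hydrogen sulfate
Conditions: SO3·pyridine (5 equiv), pyridine, 40 °C; aq. NaHCO3
Reagents that add atoms: sulfur trioxide–pyridine complex 37, O=S(=O)([O-])[n+]1ccccc1
Why: O-Sulfation with an amine–SO3 complex, regioselective by construction because the 7''-hydroxyl is the only free hydroxyl in 36, in a base too weak to enolise the flavanone.

Step 20
Reactants: 38 5-(benzyloxy)-2-[4-(benzyloxy)phenyl]-8-[(2R,3S)-5,7,4'-tris(benzyloxy)-4-oxoflavan-3-yl]-4-oxo-4H-chromen-7-yl hydrogen sulfate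
Product: 39 (2R,3S)-5,7,4'-trihydroxy-3-[5-hydroxy-2-(4-hydroxyphenyl)-4-oxo-7-(sulfooxy)-4H-chromen-8-yl]flavan-4-one (CNP0271389.1)
Conditions: H2 (1 atm), Pd on carbon (10 wt %), THF/MeOH, 25 °C; acid-form sulfonic resin, 0 °C
Reagents that add atoms: none
Why: Catalytic hydrogenolysis of the five benzyl ethers at atmospheric pressure under neutral conditions, which should leave the aryl sulfate salt, the flavone double bond, both ketones and the C2 and C3 stereocentres untouched.

## Compound list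

1 | 2,4,6-trihydroxyacetophenone | CC(=O)c1c(O)cc(O)cc1O | starting material
2 | benzyl bromide | BrCc1ccccc1 | starting material
3 | 1-[2,4-bis(benzyloxy)-6-hydroxyphenyl]ethan-1-one | CC(=O)c1c(O)cc(OCc2ccccc2)cc1OCc1ccccc1 | intermediate
4 | di-tert-butyl dicarbonate | CC(C)(C)OC(=O)OC(=O)OC(C)(C)C | starting material
5 | tert-butyl 3-[2,4-bis(benzyloxy)-6-hydroxyphenyl]-3-oxopropanoate | CC(C)(C)OC(=O)CC(=O)c1c(O)cc(OCc2ccccc2)cc1OCc1ccccc1 | intermediate
6 | 4-(benzyloxy)benzaldehyde | O=Cc1ccc(OCc2ccccc2)cc1 | starting material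
7 | tert-butyl 2-[2,4-bis(benzyloxy)-6-hydroxybenzoyl]-3-[4-(benzyloxy)phenyl]prop-2-enoate (E/Z mixture) | CC(C)(C)OC(=O)C(=Cc1ccc(OCc2ccccc2)cc1)C(=O)c1c(O)cc(OCc2ccccc2)cc1OCc1ccccc1 | intermediate
8 | tert-butyl (2R,3S)-5,7-bis(benzyloxy)-2-[4-(benzyloxy)phenyl]-4-oxochromane-3-carboxylate (2,3-trans) | O=C1c2c(OCc3ccccc3)cc(OCc3ccccc3)cc2O[C@@H](c2ccc(OCc3ccccc3)cc2)[C@@H]1C(=O)OC(C)(C)C | intermediate
9 | tert-butyl (2R,4R)-2,3-trans-3,4-trans-5,7-bis(benzyloxy)-2-[4-(benzyloxy)phenyl]-4-hydroxychromane-3-carboxylate | O[C@H]1c2c(OCc3ccccc3)cc(OCc3ccccc3)cc2O[C@@H](c2ccc(OCc3ccccc3)cc2)[C@@H]1C(=O)OC(C)(C)C | intermediate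
10 | tert-butyldimethylsilyl trifluoromethanesulfonate | CC(C)(C)[Si](C)(C)OS(=O)(=O)C(F)(F)F | starting material
11 | tert-butyl (2R,4R)-2,3-trans-3,4-trans-5,7-bis(benzyloxy)-2-[4-(benzyloxy)phenyl]-4-(tert-butyldimethylsilyloxy)chromane-3-carboxylate | CC(C)(C)[Si](C)(C)O[C@H]1c2c(OCc3ccccc3)cc(OCc3ccccc3)cc2O[C@@H](c2ccc(OCc3ccccc3)cc2)[C@@H]1C(=O)OC(C)(C)C | intermediate
12 | [(2R,4R)-2,3-trans-3,4-trans-5,7,4'-tris(benzyloxy)-4-(tert-butyldimethylsilyloxy)flavan-3-yl]methanol | CC(C)(C)[Si](C)(C)O[C@H]1c2c(OCc3ccccc3)cc(OCc3ccccc3)cc2O[C@@H](c2ccc(OCc3ccccc3)cc2)[C@@H]1CO | intermediate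
13 | (2R,4R)-2,3-trans-3,4-trans-5,7,4'-tris(benzyloxy)-4-(tert-butyldimethylsilyloxy)flavan-3-carbaldehyde | CC(C)(C)[Si](C)(C)O[C@H]1c2c(OCc3ccccc3)cc(OCc3ccccc3)cc2O[C@@H](c2ccc(OCc3ccccc3)cc2)[C@@H]1C=O | intermediate
14 | dimethyl (1-diazo-2-oxopropyl)phosphonate | COP(=O)(OC)C(=[N+]=[N-])C(C)=O | starting material
15 | (2R,4R)-2,3-trans-3,4-trans-5,7,4'-tris(benzyloxy)-4-(tert-butyldimethylsilyloxy)-3-ethynylflavan | CC(C)(C)[Si](C)(C)O[C@H]1c2c(OCc3ccccc3)cc(OCc3ccccc3)cc2O[C@@H](c2ccc(OCc3ccccc3)cc2)[C@@H]1C#C | intermediate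
16 | tert-butyl hydroperoxide | CC(C)(C)OO | starting material
17 | triisopropylsilyl trifluoromethanesulfonate | CC(C)[Si](OS(=O)(=O)C(F)(F)F)(C(C)C)C(C)C | starting material
18 | lithium acetylide of 15 | CC(C)(C)[Si](C)(C)O[C@H]1c2c(OCc3ccccc3)cc(OCc3ccccc3)cc2O[C@@H](c2ccc(OCc3ccccc3)cc2)[C@@H]1C#C[Li] | intermediate (not isolated)
19 | lithium ynolate from 18 | CC(C)(C)[Si](C)(C)O[C@H]1c2c(OCc3ccccc3)cc(OCc3ccccc3)cc2O[C@@H](c2ccc(OCc3ccccc3)cc2)[C@@H]1C#CO[Li] | intermediate (not isolated)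
20 | (2R,4R)-2,3-trans-3,4-trans-5,7,4'-tris(benzyloxy)-4-(tert-butyldimethylsilyloxy)-3-[(triisopropylsilyloxy)ethynyl]flavan | CC(C)(C)[Si](C)(C)O[C@H]1c2c(OCc3ccccc3)cc(OCc3ccccc3)cc2O[C@@H](c2ccc(OCc3ccccc3)cc2)[C@@H]1C#CO[Si](C(C)C)(C(C)C)C(C)C | intermediate
21 | 3-ethoxycyclobut-2-en-1-one | CCOC1=CC(=O)C1 | starting material
22 | benzyl alcohol | OCc1ccccc1 | starting material
23 | 3-(benzyloxy)cyclobut-2-en-1-one | O=C1C=C(OCc2ccccc2)C1 | intermediate
24 | 3-(benzyloxy)buta-1,3-dien-1-one (vinylketene) | C=C(OCc1ccccc1)C=C=O | intermediate (not isolated)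
25 | 4-[1-(benzyloxy)vinyl]-2-(flavan-3-yl)-3-(triisopropylsilyloxy)cyclobut-2-en-1-one (flavan as in 20; C4 of the cyclobutenone unassigned) | CC(C)(C)[Si](C)(C)O[C@H]1c2c(OCc3ccccc3)cc(OCc3ccccc3)cc2O[C@@H](c2ccc(OCc3ccccc3)cc2)[C@@H]1C1=C(O[Si](C(C)C)(C(C)C)C(C)C)C(C(=C)OCc2ccccc2)C1=O | intermediate (not isolated)
26 | 5-(benzyloxy)-2-(flavan-3-yl)-3-(triisopropylsilyloxy)hexa-1,3,5-trien-1-one (dienylketene; flavan as in 20) | CC(C)(C)[Si](C)(C)O[C@H]1c2c(OCc3ccccc3)cc(OCc3ccccc3)cc2O[C@@H](c2ccc(OCc3ccccc3)cc2)[C@@H]1C(=C=O)/C(O[Si](C(C)C)(C(C)C)C(C)C)=C\C(=C)OCc1ccccc1 | intermediate (not isolated)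
27 | 5-(benzyloxy)-2-(flavan-3-yl)-3-(triisopropylsilyloxy)cyclohexa-2,4-dien-1-one (flavan as in 20) | CC(C)(C)[Si](C)(C)O[C@H]1c2c(OCc3ccccc3)cc(OCc3ccccc3)cc2O[C@@H](c2ccc(OCc3ccccc3)cc2)[C@@H]1C1=C(O[Si](C(C)C)(C(C)C)C(C)C)C=C(OCc2ccccc2)CC1=O | intermediate (not isolated)
28 | (2R,4R)-2,3-trans-3,4-trans-5,7,4'-tris(benzyloxy)-4-(tert-butyldimethylsilyloxy)-3-[4-(benzyloxy)-2-hydroxy-6-(triisopropylsilyloxy)phenyl]flavan | CC(C)(C)[Si](C)(C)O[C@H]1c2c(OCc3ccccc3)cc(OCc3ccccc3)cc2O[C@@H](c2ccc(OCc3ccccc3)cc2)[C@@H]1c1c(O)cc(OCc2ccccc2)cc1O[Si](C(C)C)(C(C)C)C(C)C | intermediate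
29 | paraformaldehyde (as formaldehyde) | C=O | starting material
30 | (2R,4R)-2,3-trans-3,4-trans-5,7,4'-tris(benzyloxy)-4-(tert-butyldimethylsilyloxy)-3-[4-(benzyloxy)-3-formyl-2-hydroxy-6-(triisopropylsilyloxy)phenyl]flavan | CC(C)(C)[Si](C)(C)O[C@H]1c2c(OCc3ccccc3)cc(OCc3ccccc3)cc2O[C@@H](c2ccc(OCc3ccccc3)cc2)[C@@H]1c1c(O)c(C=O)c(OCc2ccccc2)cc1O[Si](C(C)C)(C(C)C)C(C)C | intermediate
31 | 1-(benzyloxy)-4-ethynylbenzene | C#Cc1ccc(OCc2ccccc2)cc1 | starting material
32 | propargylic alcohol from 30 and 31 (carbinol epimers) | CC(C)(C)[Si](C)(C)O[C@H]1c2c(OCc3ccccc3)cc(OCc3ccccc3)cc2O[C@@H](c2ccc(OCc3ccccc3)cc2)[C@@H]1c1c(O)c(C(O)C#Cc2ccc(OCc3ccccc3)cc2)c(OCc2ccccc2)cc1O[Si](C(C)C)(C(C)C)C(C)C | intermediate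
33 | ortho-hydroxyaryl ynone from 32 | CC(C)(C)[Si](C)(C)O[C@H]1c2c(OCc3ccccc3)cc(OCc3ccccc3)cc2O[C@@H](c2ccc(OCc3ccccc3)cc2)[C@@H]1c1c(O)c(C(=O)C#Cc2ccc(OCc3ccccc3)cc2)c(OCc2ccccc2)cc1O[Si](C(C)C)(C(C)C)C(C)C | intermediate
34 | 8-[(2R,4R)-2,3-trans-3,4-trans-5,7,4'-tris(benzyloxy)-4-(tert-butyldimethylsilyloxy)flavan-3-yl]-5-(benzyloxy)-2-[4-(benzyloxy)phenyl]-7-(triisopropylsilyloxy)-4H-chromen-4-one | CC(C)(C)[Si](C)(C)O[C@H]1c2c(OCc3ccccc3)cc(OCc3ccccc3)cc2O[C@@H](c2ccc(OCc3ccccc3)cc2)[C@@H]1c1c(O[Si](C(C)C)(C(C)C)C(C)C)cc(OCc2ccccc2)c2c(=O)cc(-c3ccc(OCc4ccccc4)cc3)oc12 | intermediate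
35 | 8-[(2R,4R)-2,3-trans-3,4-trans-5,7,4'-tris(benzyloxy)-4-hydroxyflavan-3-yl]-5-(benzyloxy)-2-[4-(benzyloxy)phenyl]-7-hydroxy-4H-chromen-4-one | O[C@H]1c2c(OCc3ccccc3)cc(OCc3ccccc3)cc2O[C@@H](c2ccc(OCc3ccccc3)cc2)[C@@H]1c1c(O)cc(OCc2ccccc2)c2c(=O)cc(-c3ccc(OCc4ccccc4)cc3)oc12 | intermediate
36 | (2R,3S)-5,7,4'-tris(benzyloxy)-3-{5-(benzyloxy)-2-[4-(benzyloxy)phenyl]-7-hydroxy-4-oxo-4H-chromen-8-yl}flavan-4-one | O=C1c2c(OCc3ccccc3)cc(OCc3ccccc3)cc2O[C@@H](c2ccc(OCc3ccccc3)cc2)[C@@H]1c1c(O)cc(OCc2ccccc2)c2c(=O)cc(-c3ccc(OCc4ccccc4)cc3)oc12 | intermediate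
37 | sulfur trioxide–pyridine complex | O=S(=O)([O-])[n+]1ccccc1 | starting material
38 | 5-(benzyloxy)-2-[4-(benzyloxy)phenyl]-8-[(2R,3S)-5,7,4'-tris(benzyloxy)-4-oxoflavan-3-yl]-4-oxo-4H-chromen-7-yl hydrogen sulfate | O=C1c2c(OCc3ccccc3)cc(OCc3ccccc3)cc2O[C@@H](c2ccc(OCc3ccccc3)cc2)[C@@H]1c1c(OS(=O)(=O)O)cc(OCc2ccccc2)c2c(=O)cc(-c3ccc(OCc4ccccc4)cc3)oc12 | intermediate
39 | (2R,3S)-5,7,4'-trihydroxy-3-[5-hydroxy-2-(4-hydroxyphenyl)-4-oxo-7-(sulfooxy)-4H-chromen-8-yl]flavan-4-one (CNP0271389.1) | O=C1c2c(O)cc(O)cc2O[C@@H](c2ccc(O)cc2)[C@@H]1c1c(OS(=O)(=O)O)cc(O)c2c(=O)cc(-c3ccc(O)cc3)oc12 | target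

## Step count and risks

Total: 20 steps. Longest linear sequence: 19 steps (steps 1–10 and 12–20); step 11 is a one-step side branch.

Steps most likely to fail:

1. Step 12 (key benzannulation). The bimolecular ketene–ynol ether cycloaddition may be outrun at 80–110 °C by ketene dimerisation, or the hindered silyl ynol ether may be lost by a thermal 1,3-silyl shift before it is intercepted. The fallback sets out from 20 and comes back at 28, and separates the bimolecular event from the heating. Ethyl but-2-ynoate and 22 are joined by PMe3-catalysed conjugate addition to ethyl (E)-3-(benzyloxy)but-2-enoate F1. Hydrolysis with LiOH gives (E)-3-(benzyloxy)but-2-enoic acid F2, and oxalyl chloride with catalytic DMF gives (E)-3-(benzyloxy)but-2-enoyl chloride F3. Slow addition of Et3N to F3 and 20 in CH2Cl2 at 0–25 °C generates the same vinylketene 24 by 1,4-dehydrochlorination, so the [2+2] cycloaddition to 25 takes place at ambient temperature. The ketene-free 25 is then heated in toluene (80–110 °C), where the purely intramolecular ring opening and six-electron closure should lead to 28.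

2. Step 4 (asymmetric oxa-Michael closure). Facial selectivity may be poor because the ortho-benzyloxy group twists the aryl ketone out of the catalyst-bound plane, and the enantiomeric purity may erode through reversible ring opening of the β-keto ester. The fallback sets out from 5 and comes back at 8. Condensation of 5 with N,N-dimethylformamide dimethyl acetal (toluene, 80 °C) closes the pyranone first, giving tert-butyl 5,7-bis(benzyloxy)-4-oxo-4H-chromene-3-carboxylate F4. Asymmetric conjugate addition of 4-(benzyloxy)phenylboronic acid then sets C2; the catalyst is Pd(OCOCF3)2 with the enantiomer of the t-BuPyOx ligand that gives 2R (NH4PF6, H2O, 1,2-dichloroethane, 60 °C). Protonation to the trans β-keto ester gives 8.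

3. Step 11 (alkoxy exchange on the cyclobutenone). The acid and the alcohol may cleave the strained vinylogous ester to open-chain butenoates, or the exchange may stall short of completion. The fallback sets out from 21 and comes back at 23. Hydrolysis of 21 with cold 2 M HCl gives the vinylogous acid cyclobutane-1,3-dione F5, which is O-benzylated under Mitsunobu conditions (22, PPh3, diisopropyl azodicarboxylate, THF, 0 °C) to give 23.

## Further compounds

F1 | step 12 | ethyl (E)-3-(benzyloxy)but-2-enoate | CCOC(=O)/C=C(\C)OCc1ccccc1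
F2 | step 12 | (E)-3-(benzyloxy)but-2-enoic acid | OC(=O)/C=C(\C)OCc1ccccc1
F3 | step 12 | (E)-3-(benzyloxy)but-2-enoyl chloride | ClC(=O)/C=C(\C)OCc1ccccc1
F4 | step 4 | tert-butyl 5,7-bis(benzyloxy)-4-oxo-4H-chromene-3-carboxylate | CC(C)(C)OC(=O)c1coc2cc(OCc3ccccc3)cc(OCc3ccccc3)c2c1=O
F5 | step 11 | cyclobutane-1,3-dione | O=C1CC(=O)C1
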